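5 questions stand on these flasks, and the argument below rests on two times, how long the catalyst works and how long the feed lasts.

| flask | starting material | reagent | second substrate | free catalyst | temperature | remark | time |
|---|---|---|---|---|---|---|---|
| alpha | 1 mM | 1.3 mM | 0.50 mM | 67 µM | 25 °C | run made earlier |  |
| delta | 1 mM | 1.3 mM | 0.25 mM | 67 µM | 25 °C | run made earlier |  |
| oak | 1.0 mM | 1.30 mM | 0.500 mM | 67 µM | 25 °C | everything together at the start | 10 min |
| larch | 1.0 mM (fed, over 2.0 min) | 1.30 mM | 0.500 mM | 67 µM | 25 °C | all else is in the flask from the start; the feed brings no volume worth counting | 10 min |
| maple | 1.0 mM (fed, over 2.0 min) | 1.30 mM | 0.500 mM | 67 µM |  | the addition at 5 °C, then warmed to 25 °C; the feed brings no volume worth counting | 10 min |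
| elm | 1.0 mM | 1.30 mM | 0.500 mM | 67 µM |  | everything together at the start at 5 °C, warmed to 25 °C at 2.0 min | 10 min |

- alpha (time / min: target / %): 1.50: 48.2; 3.00: 46.9; 5.00: 46.6; 6.00: 46.0
- delta (time / s: target / %): 10.0: 33.0; 12.0: 34.9; 25.0: 44.3; 60.0: 48.3

(readings scatter by 0.5 percentage points)

- the best flask by amount of target, in percent of the starting material charged; "all alike" if 1.5 percentage points covers them all (oak / larch / maple / elm / all alike)
- amount of target at the end, in percent of the starting material charged, oak
- amount of target at the end, in percent of the starting material charged, larch
- amount of target at the end, in percent of the starting material charged, maple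
- amount of target at the end, in percent of the starting material charged, elm

- the earlier runs were read with a standard deviation of 0.5 percentage points
- the earlier runs do not show what temperature does; that part of a forecast is a guess

1. Target stalls near 48.2% in alpha and 48.3% in delta, with half the second substrate. My own reading, which these runs cannot prove, is that the free catalyst dies while starting material remains.

2. Then, with [reagent] taken as steady, the decay is pseudo-first-order with a rate constant that fades as exp(−t/τ). Integrating it, L = ln(charged [starting material] / present [starting material]) approaches a ceiling, and the gap shrinks by that same exponential. The last delta reading, with target counted as the starting material consumed, gives the ceiling, 0.660.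

3. The gaps at 10.0 s and 25.0 s then give τ = 12.0 s, the working time of the catalyst, a value that carries the scatter of those readings.

4. In larch the feed lasts 2.0 min, ten times τ, so 90.0% of the charge arrives after the first τ has passed. A portion fed at time t meets what remains of the ceiling, ceiling·exp(−t/τ), which at small conversion I take as its converted share, and averaging that over the feed gives the dose, ceiling·τ/feed time, which I put at 6.61% of the charge.

5. I expect oak a little under alpha's 46.0%. The cold is a guess, but if it lengthens τ, elm stands to gain, and elm is my pick.

6. The forecast differs from my reckoning. It reads the stall as “a side reaction second order in starting material” and gives 44.5% for oak, 73% for larch, 60% for maple and 45.5% for elm, with larch best.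

The simulation gives 45.4% for oak, 7.69% for larch, 49.4% for maple and 73.0% for elm, with elm best.

    starting material + reagent + free catalyst → free catalyst + target (k = 7.20 × 10⁵ M⁻² s⁻¹, Ea = 13.0 kJ mol⁻¹)
    second substrate + reagent + free catalyst → free catalyst + second product (k = 6.50 × 10⁵ M⁻² s⁻¹, Ea = 15.0 kJ mol⁻¹)
    free catalyst → spent catalyst (k = 0.0660 s⁻¹, Ea = 76.0 kJ mol⁻¹)
    target → over-reaction product (k = 6.90 × 10⁻⁵ s⁻¹, Ea = 93.0 kJ mol⁻¹)
    (constants at 25 °C)

In larch the free catalyst had a half-life of 0.18 min at 0.119 min, far shorter than the feed of 2.0 min, and at 2.00 min it stood at 0.0363% of its charge, with 92.0% of the starting material still there. The dose of 6.61%, reckoned with τ = 12.0 s, lies near larch's 7.69%, and for a flask like larch with 0.17 mM of free catalyst, the dose scaled by the catalyst charge is 16.8%, where that flask gives 13.5%.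

The runs are simulated for an exercise.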